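## Retrosynthetic overview

1. The tricycle is opened at C7–C16 (five-membered ring B) and C4–C16 (six-membered ring A) to a 14-membered cembranoid; both bonds are to form in one flask by two transannular cation–olefin closures.
2. C16 serves first as nucleophile (isopropenyl CH2 onto a 3,4-epoxide) and then as electrophile (allyl cation released from a C1,C2-cyclic carbonate).
3. The cembranoid epoxy carbonate comes from an isopropylidene dienol by hydroxyl-directed singlet-oxygen ene reaction and directed epoxidation; C2 is set by oxazaborolidine reduction of a cross-conjugated dienone.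
4. The 14-membered dienone comes from an acyclic (2E,6E)-acid chloride by acylium–olefin macrocyclisation (C1–C2), the laboratory counterpart of the ring closure of geranylgeranyl diphosphate to cembrene.
5. The chain comes from 8-oxo-geranate and a citronellyl zinc reagent (C9–C10). Ring order: 14-membered ring, then ring A, then ring B, which leaves the 11-membered ring C.

Assumption: methyl (2E)-geranate and (R)-citronellyl bromide are bought as single isomers.

Numbering: compounds 10–17 and F3–F5 use cembrane/trinervitane numbering (C1 carries C15 with C16 and C17; Me-18 on C4, C19 on C8, Me-20 on C12). The descriptor at C12 reads R or S depending on the substituents at C1; the centre itself is never touched.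

The route is a proposal: steps 1–8 rest on known reaction types, step 9 is a new cascade.

## Route

Step 1
Reactants: 1 methyl (2E)-geranate [methyl (2E)-3,7-dimethylocta-2,6-dienoate]
Product: 2 methyl (2E,6E)-3,7-dimethyl-8-oxoocta-2,6-dienoate
Conditions: SeO2 (1.1 equiv), 95% EtOH, reflux
Reagents that add atoms: selenium dioxide, O=[Se]=O
Why: Riley allylic oxidation: SeO2 attacks only the electron-rich 6,7-alkene (the enoate alkene is deactivated) and, by the ene/[2,3]-sigmatropic sequence, oxidises the (E)-methyl group to the (E)-enal; no stereocentre is formed.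

Step 2
Reactants: 2 methyl (2E,6E)-3,7-dimethyl-8-oxoocta-2,6-dienoate; 3 (R)-citronellyl bromide [(6R)-8-bromo-2,6-dimethyloct-2-ene]
Product: 6 methyl (2E,6E,8R,11R)-8-hydroxy-3,7,11,15-tetramethylhexadeca-2,6,14-trienoate, via (R)-citronellylmagnesium bromide 4 (not isolated), via bis[(R)-citronellyl]zinc 5 (not isolated)
Conditions: 3, Mg, Et2O; ZnCl2 (0.5 equiv), then 1,4-dioxane, filter; (+)-MIB [(2R)-3-exo-morpholinoisoborneol, 5 mol%], 2, toluene, 0 °C; aq. NH4Cl
Reagents that add atoms: none
Why: Amino-alcohol-catalysed enantioselective 1,2-addition of a salt-free dialkylzinc to an α-methyl enal (Noyori/Nugent type; the ester is inert to R2Zn): the (+)-MIB–zinc complex delivers the citronellyl group to the Re face and sets C8 (later C9) as R, while C11 (later C12) comes unchanged from 3.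

Step 3
Reactants: 6 methyl (2E,6E,8R,11R)-8-hydroxy-3,7,11,15-tetramethylhexadeca-2,6,14-trienoate
Product: 7 (2E,6E,8R,11R)-8-hydroxy-3,7,11,15-tetramethylhexadeca-2,6,14-trienoic acid
Conditions: LiOH·H2O, THF/MeOH/H2O, 45 °C; then cold aq. HCl to pH 3
Reagents that add atoms: lithium hydroxide, [Li+].[OH-]
Why: Saponification of the β,β-disubstituted enoate; the allylic alcohol, the alkenes and both stereocentres are not affected.

Step 4
Reactants: 7 (2E,6E,8R,11R)-8-hydroxy-3,7,11,15-tetramethylhexadeca-2,6,14-trienoic acid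
Product: 8 (2E,6E,8R,11R)-8-acetoxy-3,7,11,15-tetramethylhexadeca-2,6,14-trienoic acid
Conditions: Ac2O, pyridine, DMAP (cat.), CH2Cl2, rt; then H2O/THF
Reagents that add atoms: acetic anhydride, CC(=O)OC(C)=O
Why: DMAP-catalysed acetylation of the secondary allylic alcohol installs the acetate of the target with retention; the mixed anhydride formed at the acid is cleaved again in the aqueous quench.

Step 5
Reactants: 8 (2E,6E,8R,11R)-8-acetoxy-3,7,11,15-tetramethylhexadeca-2,6,14-trienoic acid
Product: 11 (3E,7E,9R,12R)-2-oxocembra-1(15),3,7-trien-9-yl acetate (14-membered cross-conjugated dienone with an isopropylidene group at C1), via acid chloride 9 (not isolated), via 15-chloro ketone 10 (not isolated)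
Conditions: (COCl)2, benzene, rt, evaporate; SnCl4 (1.1 equiv), CH2Cl2 (1 mM, slow addition), −78 °C; aq. NaHCO3; crude, DBU, benzene, rt
Reagents that add atoms: none
Why: Friedel–Crafts-type acylium–olefin macrocyclisation (Kato's cembranoid ring closure): the (E)-enoyl cation cannot reach the 7,8-alkene in a six-membered ring and that alkene is deactivated by the allylic acetate, so the terminal isopropylidene attacks through its CH carbon (C1), chloride traps the C15 cation, and DBU removes HCl by E1cB to give the dienone in which C1 is no longer a stereocentre.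

Step 6
Reactants: 11 (3E,7E,9R,12R)-2-oxocembra-1(15),3,7-trien-9-yl acetate
Product: 12 (2S,3E,7E,9R,12R)-2-hydroxycembra-1(15),3,7-trien-9-yl acetate
Conditions: (R)-1-methyl-3,3-diphenyl-tetrahydropyrrolo[1,2-c][1,3,2]oxazaborole [(R)-Me-CBS, 20 mol%], catecholborane, toluene, −78 °C
Reagents that add atoms: none
Why: Corey–Bakshi–Shibata reduction: the α-branched, fully substituted isopropylidene-vinyl group acts as the large and the C3 vinyl group as the small substituent, so the (R)-catalyst gives the (2S)-bis-allylic alcohol (the spatial arrangement of C2 in the target); catecholborane avoids hydroboration and 1,4-reduction.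

Step 7
Reactants: 12 (2S,3E,7E,9R,12R)-2-hydroxycembra-1(15),3,7-trien-9-yl acetate
Product: 14 (1S,2S,3S,4S,7E,9R,12S)-3,4-epoxy-1,2-dihydroxycembra-7,15-dien-9-yl acetate, via C1 hydroperoxide 13 (not isolated)
Conditions: O2, hν (sodium lamp), tetraphenylporphyrin (cat.), CH2Cl2, −20 °C, to 1 equiv uptake; then Ti(OiPr)4 (10 mol%), 4 Å molecular sieves, −20 → 0 °C
Reagents that add atoms: dioxygen, O=O
Why: Schenck ene reaction followed by titanium-catalysed oxygen transfer (Adam's hydroxy-epoxidation): hydrogen-bonded singlet oxygen attacks the tetrasubstituted alkene syn to the C2 hydroxyl and abstracts a methyl hydrogen, leaving a C1 hydroperoxide and the isopropenyl group, and Ti(OiPr)4 then passes the distal peroxide oxygen to the trisubstituted 3,4-alkene syn to the C2 oxygen in the A(1,3)-minimised conformer (threo), which sets C3 and C4 from C2.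

Step 8
Reactants: 14 (1S,2S,3S,4S,7E,9R,12S)-3,4-epoxy-1,2-dihydroxycembra-7,15-dien-9-yl acetate
Product: 15 (1S,2S,3S,4S,7E,9R,12S)-9-acetoxy-3,4-epoxycembra-7,15-diene-1,2-diyl carbonate (cyclic carbonate of the C1/C2 diol)
Conditions: 1,1′-carbonyldiimidazole, toluene, 80 °C
Reagents that add atoms: 1,1′-carbonyldiimidazole, O=C(n1ccnc1)n1ccnc1
Why: Cyclic carbonate formation (acyl imidazole at the C2 hydroxyl, then 5-exo closure by the C1 hydroxyl) under base-free conditions, so no Payne rearrangement occurs; it removes the free hydroxyls that would cause pinacol shifts in step 9 and makes C1–O a latent leaving group.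

Step 9
Reactants: 15 (1S,2S,3S,4S,7E,9R,12S)-9-acetoxy-3,4-epoxycembra-7,15-diene-1,2-diyl carbonate
Product: 17 (2R,3R,4S,7R,9R,12R,16S)-2,3-dihydroxytrinervita-1(15),8(19)-dien-9-yl acetate (target), via secotrinervitadiene carbonate 16 (not isolated)
Conditions: BF3·OEt2 (0.3 equiv), 2,6-di-tert-butyl-4-methylpyridine (0.3 equiv), CH2Cl2 (5 mM), −78 °C, 1 h, then −20 °C; aq. NaHCO3
Reagents that add atoms: none
Why: Proposed new method: one-flask double transannular cyclisation in which C16 reacts first as nucleophile and then as electrophile — (a) BF3 opens the oxirane at the tertiary C4 (C3 is deactivated by the C2 carbonate oxygen) with anti attack of the isopropenyl CH2 through a chair, the known epoxy-olefin closure of the secotrinervitane type, and inversion at C4 puts Me-18 cis and C5 trans to the C3 oxygen; (b) the 1-methylcyclohexyl-type C15 cation loses H16 to give the endocyclic alkene 16; (c) on warming, the strained trans-fused and now tertiary allylic carbonate ionises at C1, as vinylethylene carbonates do, and the C1–C15–C16 allyl cation is captured at C16 by the 7,8-alkene on the face of the C5–C6 tether (cis-hydrindane; the short C8–C14 belt only reaches with H7 cis to H16); (d) the C8 cation, transiently bridged by the C9 acetate, loses a C19 proton to the hindered pyridine and the C2 hemicarbonate loses CO2 on work-up; the closest known reaction types are Lewis-acid epoxy-polyene cyclisation and SN1′ cation–olefin cyclisation of allylic esters.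

## Compound list

1 | methyl (2E)-geranate | COC(=O)/C=C(\C)CCC=C(C)C | starting material
2 | methyl (2E,6E)-3,7-dimethyl-8-oxoocta-2,6-dienoate | COC(=O)/C=C(\C)CC/C=C(\C)C=O | intermediate
3 | (R)-citronellyl bromide, (6R)-8-bromo-2,6-dimethyloct-2-ene | BrCC[C@H](C)CCC=C(C)C | starting material
4 | [(3R)-3,7-dimethyloct-6-en-1-yl]magnesium bromide | Br[Mg]CC[C@H](C)CCC=C(C)C | intermediate (not isolated)
5 | bis[(3R)-3,7-dimethyloct-6-en-1-yl]zinc | CC(C)=CCC[C@@H](C)CC[Zn]CC[C@H](C)CCC=C(C)C | intermediate (not isolated)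
6 | methyl (2E,6E,8R,11R)-8-hydroxy-3,7,11,15-tetramethylhexadeca-2,6,14-trienoate | COC(=O)/C=C(\C)CC/C=C(\C)[C@H](O)CC[C@H](C)CCC=C(C)C | intermediate
7 | (2E,6E,8R,11R)-8-hydroxy-3,7,11,15-tetramethylhexadeca-2,6,14-trienoic acid | OC(=O)/C=C(\C)CC/C=C(\C)[C@H](O)CC[C@H](C)CCC=C(C)C | intermediate
8 | (2E,6E,8R,11R)-8-acetoxy-3,7,11,15-tetramethylhexadeca-2,6,14-trienoic acid | OC(=O)/C=C(\C)CC/C=C(\C)[C@H](OC(C)=O)CC[C@H](C)CCC=C(C)C | intermediate
9 | (2E,6E,8R,11R)-8-acetoxy-3,7,11,15-tetramethylhexadeca-2,6,14-trienoyl chloride | ClC(=O)/C=C(\C)CC/C=C(\C)[C@H](OC(C)=O)CC[C@H](C)CCC=C(C)C | intermediate (not isolated)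
10 | (3E,7E,9R,12R)-15-chloro-2-oxocembra-3,7-dien-9-yl acetate, both C1 epimers | CC(C)(Cl)C1CC[C@@H](C)CC[C@@H](OC(C)=O)/C(C)=C/CC/C(C)=C/C1=O | intermediate (not isolated)
11 | (3E,7E,9R,12R)-2-oxocembra-1(15),3,7-trien-9-yl acetate | CC(C)=C1CC[C@@H](C)CC[C@@H](OC(C)=O)/C(C)=C/CC/C(C)=C/C1=O | intermediate
12 | (2S,3E,7E,9R,12R)-2-hydroxycembra-1(15),3,7-trien-9-yl acetate | CC(C)=C1CC[C@@H](C)CC[C@@H](OC(C)=O)/C(C)=C/CC/C(C)=C/[C@@H]1O | intermediate
13 | (1S,2S,3E,7E,9R,12S)-1-hydroperoxy-2-hydroxycembra-3,7,15-trien-9-yl acetate | CC(=C)[C@@]1(OO)CC[C@@H](C)CC[C@@H](OC(C)=O)/C(C)=C/CC/C(C)=C/[C@@H]1O | intermediate (not isolated)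
14 | (1S,2S,3S,4S,7E,9R,12S)-3,4-epoxy-1,2-dihydroxycembra-7,15-dien-9-yl acetate | CC(=C)[C@@]1(O)CC[C@@H](C)CC[C@@H](OC(C)=O)/C(C)=C/CC[C@]2(C)O[C@H]2[C@@H]1O | intermediate
15 | (1S,2S,3S,4S,7E,9R,12S)-9-acetoxy-3,4-epoxycembra-7,15-diene-1,2-diyl carbonate | CC(=C)[C@@]1(O2)CC[C@@H](C)CC[C@@H](OC(C)=O)/C(C)=C/CC[C@]3(C)O[C@H]3[C@@H]1OC2=O | intermediate
16 | (1S,2S,3R,4S,7E,9R,12S)-9-acetoxy-3-hydroxy-7,16-secotrinervita-7,15-diene-1,2-diyl carbonate | CC1=C[C@]2(C)CC/C=C(\C)[C@H](OC(C)=O)CC[C@H](C)CC[C@]13OC(=O)O[C@H]3[C@@H]2O | intermediate (not isolated)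
17 | (2R,3R,4S,7R,9R,12R,16S)-2,3-dihydroxytrinervita-1(15),8(19)-dien-9-yl acetate | C=C1[C@H](OC(C)=O)CC[C@H](C)CCC2=C(C)[C@@H]3[C@H]1CC[C@]3(C)[C@@H](O)[C@@H]2O | target

## Step count and risks

Total step count: 9. Longest linear sequence: 9 steps (1 → 17); 3 enters in step 2.

Steps most likely to fail:

Step 9. The risks are ionisation of the allylic carbonate before the first closure, an exocyclic instead of endocyclic alkene after the first closure, and a badly behaved C8 cation next to the C9 acetate (acetoxonium trapping to a hydroxy acetate, or an endocyclic alkene). The fallback sets out from 15 and comes back at 17. Only the first closure is run (BF3·OEt2, −78 °C, cold quench) and the secotrinervitadiene carbonate 16 is isolated. The second ring is then closed by a palladium-ene reaction instead of a cation: zerovalent palladium, Pd(PPh3)4 (10 mol%), AcOH, 75 °C. Decarboxylative ionisation of the vinyl carbonate gives a π-allyl palladium anti to the leaving oxygen, that is, on the face of the C5 tether. The 7,8-alkene inserts to form C16–C7, and syn β-hydride elimination towards C19 gives the exocyclic alkene without a C8 cation. No new compound is needed (F0).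

Step 5. The 14-membered acylium closure of a chain that is saturated between C10 and C14 may give oligomers, and SnCl4 may ionise the allylic acetate. The fallback sets out from 8 and comes back at 11; it makes the same C1–C2 bond by an aldehyde ene reaction. The acid is reduced through its isobutyl mixed anhydride (i-BuOCOCl, N-methylmorpholine; NaBH4) to the allylic alcohol (2E,6E,8R,11R)-1-hydroxy-3,7,11,15-tetramethylhexadeca-2,6,14-trien-8-yl acetate F1. MnO2 gives the enal (2E,6E,8R,11R)-3,7,11,15-tetramethyl-1-oxohexadeca-2,6,14-trien-8-yl acetate F2. Me2AlCl (CH2Cl2, 1 mM, −78 → 0 °C) closes the ring by a carbonyl-ene reaction to (3E,7E,9R,12R)-2-hydroxycembra-3,7,15-trien-9-yl acetate F3 (C1/C2 isomer mixture). Dess–Martin periodinane gives the β,γ-unsaturated ketone (3E,7E,9R,12R)-2-oxocembra-3,7,15-trien-9-yl acetate F4, and DBU moves the isopropenyl double bond into conjugation.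

Step 7. Oxygen transfer from the tertiary allylic hydroperoxide may go to the isopropenyl group, or the hydroperoxide may undergo Hock cleavage on the titanium centre. The fallback sets out from 12 and comes back at 14. The photo-oxygenation is worked up reductively (PPh3) and the diol (1S,2S,3E,7E,9R,12S)-1,2-dihydroxycembra-3,7,15-trien-9-yl acetate F5 is isolated. The 3,4-epoxide is then introduced with external t-BuOOH under VO(acac)2 catalysis, directed by the secondary C2 hydroxyl (threo by A(1,3) strain; the tertiary C1 hydroxyl and the 1,1-disubstituted alkene react more slowly).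

## Further compounds

F0 | step 9 | none | none
F1 | step 5 | (2E,6E,8R,11R)-1-hydroxy-3,7,11,15-tetramethylhexadeca-2,6,14-trien-8-yl acetate | OC/C=C(\C)CC/C=C(\C)[C@H](OC(C)=O)CC[C@H](C)CCC=C(C)C
F2 | step 5 | (2E,6E,8R,11R)-3,7,11,15-tetramethyl-1-oxohexadeca-2,6,14-trien-8-yl acetate | O=C/C=C(\C)CC/C=C(\C)[C@H](OC(C)=O)CC[C@H](C)CCC=C(C)C
F3 | step 5 | (3E,7E,9R,12R)-2-hydroxycembra-3,7,15-trien-9-yl acetate, C1/C2 isomer mixture | CC(=C)C1CC[C@@H](C)CC[C@@H](OC(C)=O)/C(C)=C/CC/C(C)=C/C1O
F4 | step 5 | (3E,7E,9R,12R)-2-oxocembra-3,7,15-trien-9-yl acetate, both C1 epimers | CC(=C)C1CC[C@@H](C)CC[C@@H](OC(C)=O)/C(C)=C/CC/C(C)=C/C1=O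
F5 | step 7 | (1S,2S,3E,7E,9R,12S)-1,2-dihydroxycembra-3,7,15-trien-9-yl acetate | CC(=C)[C@@]1(O)CC[C@@H](C)CC[C@@H](OC(C)=O)/C(C)=C/CC/C(C)=C/[C@@H]1O
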